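## Analysis of the target

Locants used throughout: N1 and C2–C6 for the pyridone, C1–C8a for the octalin (ketone carbon on C1), C1'–C6' for the cyclohexane (C1' bonded to C5).

Fischerin joins three units. A 1,4-dihydroxy-2-pyridone carries at C3 the acyl group of a cis-fused Δ3-octalin and at C5 a 7-oxabicyclo[4.1.0]heptane-2,5-diol bound through its tertiary carbinol C1'. The octalin has four contiguous stereocentres (C1, C2, C4a, C8a): the ring fusion is cis, the methyl group is cis to C8, and the acyl group is trans to both neighbours. C1 is α to the ketone and this is its stable configuration. The cis fusion, however, is what an (E,E,E)-trienoyl chain gives only through the disfavoured exo mode of an intramolecular Diels–Alder reaction.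

The cyclohexane has four stereocentres (C1', C4', C5', C6'). The pyridone, the C5'–C6' epoxide oxygen and the C4' hydroxyl lie on one face; the tertiary C1' hydroxyl lies on the other. The feature that the strategy uses is that C1' and C4' are para on this ring. If the epoxide oxygen is removed and C2'–C3' is dehydrogenated, the ring becomes a 1-aryl-cyclohexa-2,5-diene-1,4-diol with a mirror plane through C1' and C4'. All four stereocentres are therefore latent in an achiral precursor.

The two stereoclusters are insulated from each other by the flat pyridone, so each needs its own source of absolute configuration. The sensitive groups are: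
- the trans-2,3-epoxy alcohol (epoxide migration under base);
- the tertiary carbinol ortho to the acidic 4-OH (ionisation under acid);
- the N–OH group;
- the single C3=C4 alkene, which forbids hydrogenolysis and electrophilic oxidants once the octalin is attached.

The hard points are the aryl group cis to the epoxide at C1' (a carbon nucleophile adding to a C1' ketone should enter anti to the oxirane) and the cis ring fusion.

## Retrosynthetic reasoning

**34 ⇒ 33 (O–Si and O–C bonds of four protecting groups).** All four blocked oxygens of 33 are cleaved by one fluoride treatment, so no acid, strong base or hydrogen touches the epoxy diol or the alkene at the end. The N–O bond is not made late: the ring nitrogen of 33 is an N-oxide held as the 2-alkoxy tautomer of the N-hydroxypyridone, and this goes back unchanged to 18.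

**33 ⇒ 32 ⇒ 30 + 17 (C3–C(=O) bond).** The cut lies between C3 and the ketone carbon, so the octalin enters as aldehyde 17 and the heterocycle as the aryl-magnesium 31 from iodide 30. This union is placed last because 17 carries the only C=C bond of the target, while the cyclohexane is built with an epoxidising agent, a diimide reduction and an electrophilic iodination. After the union only an alcohol oxidation and the deprotection remain. 30 comes from 29 by iodination at the one remaining activated ring position, and 29 from 28 by silylation.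

**28 ⇒ 27 ⇒ 26 (the two C–O bonds of the oxirane; key disconnection).** Removing the epoxide oxygen and two hydrogens from 28 leads to the achiral dienol 26. In the forward sense, a hydroxyl-directed, catalyst-controlled mono-epoxidation of 26 must choose one of two enantiotopic alkenes and deliver oxygen syn to the C4' hydroxyl. This fixes C1', C4', C5' and C6' in one operation and gives the aryl-cis-to-epoxide relation that a ketone addition cannot give. The remaining alkene of 27 is then saturated to give 28.

**26 ⇒ 25 ⇒ 24 ⇒ 20 + 21 (C4'–H bond, then C5–C1' bond).** The C4' carbinol comes from the dienone 25 by 1,2-reduction, which must place the hydroxyl cis to the aryl group. The quaternary carbinol C1' comes from addition of the aryl-magnesium 22 to the ketone of quinone monoketal 21. No stereocentre is formed there, so the facial problem of a ketone addition does not arise. 20 comes from 19 by iodination, and 19 from commercial 18 by two aromatic substitutions.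

**17 ⇒ 16 ⇒ 15 ⇒ 13 ⇒ 11 + 5 (C1–vinyl and C2–methyl bonds, C3=C4).** The formyl carbon is a vinyl group in disguise. The C3=C4 alkene is the reduced form of a kinetic enol triflate. C1 and C2 are set together on the cis-fused enone 11 by conjugate vinyl addition on the convex face followed by enolate methylation anti to the new group.

**11 ⇒ 10 ⇒ 9 ⇒ 6 ⇒ 4 + 5, and 4 ⇒ 3 ⇒ 1 + 2 (ring fusion).** The cis fusion is not made by an intramolecular Diels–Alder reaction. It comes from the anionic oxy-Cope rearrangement of the bicyclo[2.2.2]octenol 6 (via 7 and 8), where the bicycle allows only the cis-fused product. The absolute configuration comes from the catalytic Diels–Alder reaction of 1 with 2.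

## Alternatives that were turned down

**Alternative 1:** The textbook route cuts C5–C1' as the addition of the 5-metalated heterocycle 22 to a fully oxygenated epoxy ketone A1, and makes the octalin by intramolecular Diels–Alder reaction of trienal A2. The forward key step is the 1,2-addition of 22 to A1. It was turned down for three reasons.
- The nucleophile should enter anti to the oxirane C–O bond and anti to the silyloxy group. This gives adduct A3 with the tertiary hydroxyl cis to the epoxide, the C1' epimer of what is needed. A quaternary carbinol cannot be inverted afterwards.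
- A2 should cyclise mainly through the endo mode to the trans-fused octalin. The cis-fused exo adduct is the minor product, and neither ring-fusion centre can be epimerised later.
- A1 needs about five steps in enantiopure form, so nothing is saved.

**Alternative 2:** The biomimetic route makes the acyltetramic acid A4 from tyrosine and the octalin, then expands the five-membered ring to the 5-(4-hydroxyphenyl)pyridone A5 by a 1,2-acyl shift to the oxidised benzylic carbon. N-hydroxylation and oxidative dearomatisation of the phenol follow. It was turned down because: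
- the ring expansion has no close laboratory counterpart, and it produces only a flat aryl-pyridone bond that a cross-coupling also gives;
- every oxygenation of the cyclohexane would then run on the complete molecule, in the presence of C3=C4 and with no stereocontrol from the remote octalin;
- nucleophilic epoxidation of the resulting quinol is expected syn to the tertiary hydroxyl, the wrong face.

**Alternative 3:** A [4+2] addition of singlet oxygen to the 1-aryl-cyclohexa-1,3-diene A6 gives endoperoxide A7. Epoxidation anti to the peroxide bridge, Kornblum–DeLaMare fragmentation and hydride reduction anti to the oxirane follow. The bicyclic peroxide would enforce every relative relation of the ring in four steps. It was turned down because A7 forms as a racemate from an achiral diene and an achiral reagent. No enantiotopic pair is left to differentiate, so the only catalytic remedy is a kinetic resolution that discards half the material. With the octalin attached first, the two diastereomers would form without control and the peracid would attack C3=C4. The chosen route keeps the idea of two para oxygens and ring-controlled faces, but passes through a meso intermediate.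

Key step: step 16

Remark on the chemistry (assumptions): iodination of 19 is taken to occur at C5 (para to the 2-alkoxy group), as for 2,4-dialkoxypyridines; the catalyst antipodes in steps 1 and 16 are those that give the configurations drawn, the sense being predicted by the usual models and to be confirmed on 4 and 27.

## Route

Step 1
Reactants: 1 cyclohexa-1,3-diene; 2 acrolein
Product: 3 (1R,2R,4R)-bicyclo[2.2.2]oct-5-ene-2-carbaldehyde
Conditions: 5-benzyl-2,2,3-trimethylimidazolidin-4-one·HCl (10 mol %, antipode giving the 2R adduct), MeCN–H2O 95:5, rt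
Reagents that add atoms: none
Why: Iminium-catalysed Diels–Alder reaction; the benzyl group of the catalyst shields one face of the acrolein iminium ion and the endo mode places CHO syn to the new C5=C6 bridge, so C1, C2 and C4 are set together. The minor exo isomer is removed here because it would lead to the enantiomer of 4.

Step 2
Reactants: 3 (1R,2R,4R)-bicyclo[2.2.2]oct-5-ene-2-carbaldehyde
Product: 4 (1R,4R)-bicyclo[2.2.2]oct-5-en-2-one
Conditions: Cu(OAc)2 (10 mol %), 2,2'-bipyridine (10 mol %), DABCO, O2 (1 atm), DMF, 40 °C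
Reagents that add atoms: dioxygen, O=O
Why: Copper-catalysed aerobic oxidative deformylation of an α-branched aldehyde: the enolate is oxygenated at the α-carbon and the α-hydroperoxy aldehyde fragments to ketone and formate. The bridgehead stereocentres are not touched.

Step 3
Reactants: 4 (1R,4R)-bicyclo[2.2.2]oct-5-en-2-one; 5 vinylmagnesium bromide
Product: 6 (1R,2R,4R)-2-ethenylbicyclo[2.2.2]oct-5-en-2-ol
Conditions: CeCl3, THF, −78 °C; aq. NH4Cl
Reagents that add atoms: none
Why: Cerium-modified Grignard 1,2-addition from the face flanked by the C5=C6 bridge (sp2 CH) rather than by the ethano bridge with its inward hydrogens. The vinyl group ends syn to the ring alkene, the geometry the [3,3] shift needs; a minor C2 epimer is removed by chromatography.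

Step 4
Reactants: 6 (1R,2R,4R)-2-ethenylbicyclo[2.2.2]oct-5-en-2-ol
Product: 9 trimethyl{[(4aS,8aR)-1,4,4a,7,8,8a-hexahydronaphthalen-2-yl]oxy}silane, via potassium alkoxide 7 (not isolated), via potassium enolate 8 (not isolated)
Conditions: KH, 18-crown-6, THF, 0 °C to rt; then Me3SiCl, Et3N, −78 °C
Reagents that add atoms: chlorotrimethylsilane, C[Si](C)(C)Cl
Why: Anionic oxy-Cope rearrangement through the boat transition state that the bicycle enforces: the C1–C2 bond breaks and the vinyl terminus bonds to C5 from the side of the carbinol bridge, so the new ring fusion (C4a/C8a of the target) can only be cis. The regiodefined enolate is trapped on oxygen.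

Step 5
Reactants: 9 trimethyl{[(4aS,8aR)-1,4,4a,7,8,8a-hexahydronaphthalen-2-yl]oxy}silane
Product: 10 trimethyl{[(4aS,8aR)-1,4,4a,5,6,7,8,8a-octahydronaphthalen-2-yl]oxy}silane
Conditions: H2 (1 atm), RhCl(PPh3)3 (5 mol %), benzene, rt
Reagents that add atoms: none
Why: Homogeneous hydrogenation reduces the unhindered cis-disubstituted alkene and leaves the trisubstituted silyl enol ether. The ring-B alkene must go now, before the ring-A alkene of the target exists.

Step 6
Reactants: 10 trimethyl{[(4aS,8aR)-1,4,4a,5,6,7,8,8a-octahydronaphthalen-2-yl]oxy}silane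
Product: 11 (4aR,8aR)-4a,5,6,7,8,8a-hexahydronaphthalen-2(1H)-one
Conditions: Pd(OAc)2 (1.05 equiv), MeCN, rt
Reagents that add atoms: none
Why: Saegusa–Ito oxidation: the palladium enolate formed from the enol ether undergoes β-hydride elimination towards the only sp3 neighbour, so the enone double bond is placed at C1=C2 (target locants) by the regiochemistry stored in 10.

Step 7
Reactants: 11 (4aR,8aR)-4a,5,6,7,8,8a-hexahydronaphthalen-2(1H)-one; 5 vinylmagnesium bromide
Product: 13 (3R,4S,4aR,8aR)-4-ethenyl-3-methyloctahydronaphthalen-2(1H)-one, via bromomagnesium enolate 12 (not isolated)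
Conditions: CuBr·SMe2 (10 mol %), THF, −78 to −40 °C; then DMPU, MeI, −40 to 0 °C
Reagents that add atoms: iodomethane, CI
Why: Copper-catalysed conjugate addition on the convex face of the cis-fused enone (anti to the C8a–C8 bond) sets C1. The enolate is methylated anti to the new vinyl group and sets C2 (vicinal difunctionalisation, trans).

Step 8
Reactants: 13 (3R,4S,4aR,8aR)-4-ethenyl-3-methyloctahydronaphthalen-2(1H)-one
Product: 15 (1S,2R,4aS,8aR)-1-ethenyl-2-methyl-1,2,4a,5,6,7,8,8a-octahydronaphthalen-3-yl trifluoromethanesulfonate, via lithium enolate 14 (not isolated)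
Conditions: LDA, THF, −78 °C; then N-(5-chloropyridin-2-yl)bis(trifluoromethanesulfonyl)imide, −78 to 0 °C
Reagents that add atoms: N-(5-chloropyridin-2-yl)bis(trifluoromethanesulfonyl)imide, FC(F)(F)S(=O)(=O)N(c1ccc(Cl)cn1)S(=O)(=O)C(F)(F)F
Why: Kinetic deprotonation takes the CH2 group (C4) rather than the methine C2, and O-sulfonylation stores the future C3=C4 alkene as an enol triflate.

Step 9
Reactants: 15 (1S,2R,4aS,8aR)-1-ethenyl-2-methyl-1,2,4a,5,6,7,8,8a-octahydronaphthalen-3-yl trifluoromethanesulfonate
Product: 16 (1S,2R,4aS,8aR)-1-formyl-2-methyl-1,2,4a,5,6,7,8,8a-octahydronaphthalen-3-yl trifluoromethanesulfonate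
Conditions: O3, CH2Cl2–MeOH, −78 °C; then PPh3
Reagents that add atoms: ozone, [O-][O+]=O
Why: Ozonolysis with reductive work-up; the terminal vinyl group is far more electron-rich than the enol triflate alkene, so only it is cleaved and its inner carbon becomes the future ketone carbon. C1 is not touched.

Step 10
Reactants: 16 (1S,2R,4aS,8aR)-1-formyl-2-methyl-1,2,4a,5,6,7,8,8a-octahydronaphthalen-3-yl trifluoromethanesulfonate
Product: 17 (1R,2S,4aR,8aR)-2-methyl-1,2,4a,5,6,7,8,8a-octahydronaphthalene-1-carbaldehyde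
Conditions: Pd(OAc)2 (5 mol %), PPh3 (10 mol %), HCO2H, Et3N, DMF, 60 °C
Reagents that add atoms: none
Why: Palladium-catalysed formate reduction of the enol triflate leaves the C3=C4 alkene in a fixed position. C1 may equilibrate through the enol, but the configuration drawn (formyl equatorial, trans to both neighbours) is the stable one.

Step 11
Reactants: 18 2-chloro-4-nitropyridine 1-oxide
Product: 19 2,4-bis[2-(trimethylsilyl)ethoxy]pyridine 1-oxide
Conditions: Me3SiCH2CH2OH (2.3 equiv), NaH (2.3 equiv), THF, 0 to 55 °C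
Reagents that add atoms: 2-(trimethylsilyl)ethanol, C[Si](C)(C)CCO
Why: Two nucleophilic aromatic substitutions on the N-oxide-activated ring (4-nitro first, then 2-chloro). The product is the O-locked 2-alkoxypyridine N-oxide tautomer of the N-hydroxy-2-pyridone, so the N–O bond is present from the start.

Step 12
Reactants: 19 2,4-bis[2-(trimethylsilyl)ethoxy]pyridine 1-oxide
Product: 20 5-iodo-2,4-bis[2-(trimethylsilyl)ethoxy]pyridine 1-oxide
Conditions: NIS, MeCN, rt, dark
Reagents that add atoms: N-iodosuccinimide, O=C1CCC(=O)N1I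
Why: Electrophilic aromatic iodination at C5, which is para to the 2-alkoxy group and ortho to the 4-alkoxy group; C3 lies between two alkoxy groups and is more hindered.

Step 13
Reactants: 20 5-iodo-2,4-bis[2-(trimethylsilyl)ethoxy]pyridine 1-oxide; 21 4,4-dimethoxycyclohexa-2,5-dien-1-one
Product: 24 5-(1-hydroxy-4-oxocyclohexa-2,5-dien-1-yl)-2,4-bis[2-(trimethylsilyl)ethoxy]pyridine 1-oxide, via arylmagnesium chloride 22 (not isolated), via dimethyl ketal carbinol 23 (not isolated)
Conditions: i-PrMgCl·LiCl, THF, −40 °C; 21, −40 to 0 °C; then AcOH–H2O–THF, rt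
Reagents that add atoms: water, O
Why: Iodine–magnesium exchange, 1,2-addition of the aryl-magnesium to the ketone of the quinone monoketal, and mild acid hydrolysis of the ketal to the dienone. C1' becomes quaternary without becoming a stereocentre, so no facial selectivity is needed.

Step 14
Reactants: 24 5-(1-hydroxy-4-oxocyclohexa-2,5-dien-1-yl)-2,4-bis[2-(trimethylsilyl)ethoxy]pyridine 1-oxide
Product: 25 5-[4-oxo-1-(triethylsilyloxy)cyclohexa-2,5-dien-1-yl]-2,4-bis[2-(trimethylsilyl)ethoxy]pyridine 1-oxide
Conditions: Et3SiOTf, 2,6-lutidine, CH2Cl2, −78 to 0 °C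
Reagents that add atoms: triethylsilyl trifluoromethanesulfonate, CC[Si](CC)(CC)OS(=O)(=O)C(F)(F)F
Why: Silylation of the tertiary alcohol; the silyl ether later blocks one ring face, cannot direct an oxidant and makes the bis-allylic C1'–O bond less prone to ionise.

Step 15
Reactants: 25 5-[4-oxo-1-(triethylsilyloxy)cyclohexa-2,5-dien-1-yl]-2,4-bis[2-(trimethylsilyl)ethoxy]pyridine 1-oxide
Product: 26 5-[4-hydroxy-1-(triethylsilyloxy)cyclohexa-2,5-dien-1-yl]-2,4-bis[2-(trimethylsilyl)ethoxy]pyridine 1-oxide (4-OH cis to the pyridyl ring; meso)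
Conditions: NaBH4, CeCl3·7H2O, MeOH, −78 °C
Reagents that add atoms: none
Why: Luche 1,2-reduction; hydride should attack the flat dienone on the face of the C1' oxygen and anti to the bulkier aryl group, the usual preference of 4-oxygenated 4-substituted cyclohexadienones. The new C4' hydroxyl is then cis to the pyridyl ring and the mirror plane through C1' and C4' is kept.

Step 16
Reactants: 26 5-[4-hydroxy-1-(triethylsilyloxy)cyclohexa-2,5-dien-1-yl]-2,4-bis[2-(trimethylsilyl)ethoxy]pyridine 1-oxide
Product: 27 5-[(1R,2S,5R,6R)-5-hydroxy-2-(triethylsilyloxy)-7-oxabicyclo[4.1.0]hept-3-en-2-yl]-2,4-bis[2-(trimethylsilyl)ethoxy]pyridine 1-oxide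
Conditions: VO(Oi-Pr)3 (2 mol %), C2-symmetric bis-hydroxamic acid ligand from trans-cyclohexane-1,2-diamine (3 mol %, antipode that epoxidises C5'=C6'), t-BuOOH (1.1 equiv), toluene, 0 °C
Reagents that add atoms: tert-butyl hydroperoxide, CC(C)(C)OO
Why: The hydroxyl of 26 exchanges onto the chiral vanadium(V) bis-hydroxamate, the hydroperoxide binds to the same metal, and one peroxide oxygen is passed to a flanking cis-alkene through a spiro transition state. The closest known reaction type is the vanadium/bis-hydroxamic acid-catalysed asymmetric epoxidation of allylic alcohols in its desymmetrising form on meso divinyl carbinols; the achiral parent is the vanadium-catalysed syn epoxidation of cyclohex-2-enols. The oxirane is closed by concerted, suprafacial transfer of a single oxygen atom to C5'=C6' of the existing six-membered ring (a [2+1] oxygen-atom transfer, not a cyclisation of a chain), so its two C–O bonds are cis by necessity. C5' and C6' are controlled by the directing C4' hydroxyl: oxygen is delivered syn to it, which in 26 is also the face of the pyridyl group and the face opposite to the blocking OSiEt3 group, and this places the epoxide anti to the C1' oxygen. C1' and C4' are pseudo-asymmetric in 26 and become the 1'S and 4'R stereocentres at the moment the catalyst takes the C5'=C6' arm instead of its mirror-image arm C2'=C3'; this choice is controlled only by the ligand antipode. The step needs enantiotopic-group selectivity, syn facial selectivity and mono-epoxidation. The first is sharpened because the minor enantiomer of 27 still carries the alkene the catalyst prefers and is consumed to the bis-epoxide; the second is secured by the directing hydroxyl and the silyl ether, which also stops the tertiary oxygen from directing; the third by limiting the oxidant.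

Step 17
Reactants: 27 5-[(1R,2S,5R,6R)-5-hydroxy-2-(triethylsilyloxy)-7-oxabicyclo[4.1.0]hept-3-en-2-yl]-2,4-bis[2-(trimethylsilyl)ethoxy]pyridine 1-oxide
Product: 28 5-[(1R,2S,5R,6R)-5-hydroxy-2-(triethylsilyloxy)-7-oxabicyclo[4.1.0]heptan-2-yl]-2,4-bis[2-(trimethylsilyl)ethoxy]pyridine 1-oxide
Conditions: 2-nitrobenzenesulfonohydrazide, Et3N, CH2Cl2, rt
Reagents that add atoms: none
Why: Diimide, generated in the flask, transfers two hydrogens to the remaining cis-alkene in a concerted syn fashion. Unlike metal-catalysed hydrogenation it should not cleave the allylic C–O bonds, the N-oxide or the epoxide.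

Step 18
Reactants: 28 5-[(1R,2S,5R,6R)-5-hydroxy-2-(triethylsilyloxy)-7-oxabicyclo[4.1.0]heptan-2-yl]-2,4-bis[2-(trimethylsilyl)ethoxy]pyridine 1-oxide
Product: 29 5-[(1R,2S,5R,6S)-2,5-bis(triethylsilyloxy)-7-oxabicyclo[4.1.0]heptan-2-yl]-2,4-bis[2-(trimethylsilyl)ethoxy]pyridine 1-oxide
Conditions: Et3SiCl, imidazole, DMF, rt
Reagents that add atoms: chlorotriethylsilane, CC[Si](Cl)(CC)CC
Why: Silylation of the secondary alcohol so that it neither quenches the Grignard reagent of step 20 nor is oxidised in step 21. The descriptor at C6 changes only because of the CIP priorities.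

Step 19
Reactants: 29 5-[(1R,2S,5R,6S)-2,5-bis(triethylsilyloxy)-7-oxabicyclo[4.1.0]heptan-2-yl]-2,4-bis[2-(trimethylsilyl)ethoxy]pyridine 1-oxide
Product: 30 5-[(1R,2S,5R,6S)-2,5-bis(triethylsilyloxy)-7-oxabicyclo[4.1.0]heptan-2-yl]-3-iodo-2,4-bis[2-(trimethylsilyl)ethoxy]pyridine 1-oxide
Conditions: NIS, MeCN, rt, dark
Reagents that add atoms: N-iodosuccinimide, O=C1CCC(=O)N1I
Why: Electrophilic aromatic iodination at C3, the only remaining position activated by both alkoxy groups. The conditions are neutral and the substrate no longer contains an alkene.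

Step 20
Reactants: 30 5-[(1R,2S,5R,6S)-2,5-bis(triethylsilyloxy)-7-oxabicyclo[4.1.0]heptan-2-yl]-3-iodo-2,4-bis[2-(trimethylsilyl)ethoxy]pyridine 1-oxide; 17 (1R,2S,4aR,8aR)-2-methyl-1,2,4a,5,6,7,8,8a-octahydronaphthalene-1-carbaldehyde
Product: 32 5-[(1R,2S,5R,6S)-2,5-bis(triethylsilyloxy)-7-oxabicyclo[4.1.0]heptan-2-yl]-3-{hydroxy[(1R,2S,4aR,8aR)-2-methyl-1,2,4a,5,6,7,8,8a-octahydronaphthalen-1-yl]methyl}-2,4-bis[2-(trimethylsilyl)ethoxy]pyridine 1-oxide (both carbinol epimers), via arylmagnesium chloride 31 (not isolated)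
Conditions: i-PrMgCl·LiCl, THF, −40 °C; 17, −40 to 0 °C; aq. NH4Cl
Reagents that add atoms: none
Why: Iodine–magnesium exchange gives an aryl-magnesium flanked by two alkoxy groups, which adds to the aldehyde. The configuration of the new carbinol is irrelevant because it is oxidised next, and from here on no reagent is used that attacks the C3=C4 alkene.

Step 21
Reactants: 32 5-[(1R,2S,5R,6S)-2,5-bis(triethylsilyloxy)-7-oxabicyclo[4.1.0]heptan-2-yl]-3-{hydroxy[(1R,2S,4aR,8aR)-2-methyl-1,2,4a,5,6,7,8,8a-octahydronaphthalen-1-yl]methyl}-2,4-bis[2-(trimethylsilyl)ethoxy]pyridine 1-oxide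
Product: 33 5-[(1R,2S,5R,6S)-2,5-bis(triethylsilyloxy)-7-oxabicyclo[4.1.0]heptan-2-yl]-3-[(1R,2S,4aR,8aR)-2-methyl-1,2,4a,5,6,7,8,8a-octahydronaphthalene-1-carbonyl]-2,4-bis[2-(trimethylsilyl)ethoxy]pyridine 1-oxide
Conditions: Dess–Martin periodinane, pyridine, CH2Cl2, 0 °C to rt
Reagents that add atoms: none
Why: Dess–Martin oxidation of the secondary aryl carbinol to the ketone under buffered, non-acidic conditions. C1 of the octalin is α to the new ketone but already has its stable configuration.

Step 22
Reactants: 33 5-[(1R,2S,5R,6S)-2,5-bis(triethylsilyloxy)-7-oxabicyclo[4.1.0]heptan-2-yl]-3-[(1R,2S,4aR,8aR)-2-methyl-1,2,4a,5,6,7,8,8a-octahydronaphthalene-1-carbonyl]-2,4-bis[2-(trimethylsilyl)ethoxy]pyridine 1-oxide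
Product: 34 fischerin, 3-[(1R,2S,4aR,8aR)-2-methyl-1,2,4a,5,6,7,8,8a-octahydronaphthalene-1-carbonyl]-5-[(1R,2S,5R,6R)-2,5-dihydroxy-7-oxabicyclo[4.1.0]heptan-2-yl]-1,4-dihydroxypyridin-2(1H)-one
Conditions: Bu4NF, AcOH (1:1, 6 equiv), THF–DMF, 0 °C to rt; pH 4 buffer
Reagents that add atoms: none
Why: Fluoride cleaves the two Si–O bonds and triggers β-elimination of the two silylethyl ethers (ethene and Me3SiF). This frees the 4-hydroxyl and the 2-hydroxypyridine N-oxide, which is the N-hydroxy-2-pyridone tautomer of the target. The acetic acid buffer keeps the freed alkoxides protonated so that the epoxide does not migrate.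

## Compound list

1 | cyclohexa-1,3-diene | C1=CC=CCC1 | starting material
2 | acrolein (prop-2-enal) | C=CC=O | starting material
3 | (1R,2R,4R)-bicyclo[2.2.2]oct-5-ene-2-carbaldehyde (endo) | O=C[C@@H]1C[C@@H]2C=C[C@H]1CC2 | intermediate
4 | (1R,4R)-bicyclo[2.2.2]oct-5-en-2-one | O=C1C[C@@H]2C=C[C@H]1CC2 | intermediate
5 | vinylmagnesium bromide | C=C[Mg]Br | starting material
6 | (1R,2R,4R)-2-ethenylbicyclo[2.2.2]oct-5-en-2-ol (vinyl syn to the C5=C6 bridge) | C=C[C@]1(O)C[C@@H]2C=C[C@H]1CC2 | intermediate
7 | potassium (1R,2R,4R)-2-ethenylbicyclo[2.2.2]oct-5-en-2-olate | C=C[C@]1([O-])C[C@@H]2C=C[C@H]1CC2.[K+] | intermediate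
8 | potassium (4aS,8aR)-1,4,4a,7,8,8a-hexahydronaphthalen-2-olate (cis-fused) | [K+].[O-]C1=CC[C@@H]2C=CCC[C@@H]2C1 | intermediate
9 | trimethyl{[(4aS,8aR)-1,4,4a,7,8,8a-hexahydronaphthalen-2-yl]oxy}silane | C[Si](C)(C)OC1=CC[C@@H]2C=CCC[C@@H]2C1 | intermediate
10 | trimethyl{[(4aS,8aR)-1,4,4a,5,6,7,8,8a-octahydronaphthalen-2-yl]oxy}silane | C[Si](C)(C)OC1=CC[C@@H]2CCCC[C@@H]2C1 | intermediate
11 | (4aR,8aR)-4a,5,6,7,8,8a-hexahydronaphthalen-2(1H)-one (cis-fused) | O=C1C=C[C@@H]2CCCC[C@@H]2C1 | intermediate
12 | bromomagnesium (4S,4aR,8aR)-4-ethenyl-1,4,4a,5,6,7,8,8a-octahydronaphthalen-2-olate | Br[Mg]OC1=C[C@@H](C=C)[C@@H]2CCCC[C@@H]2C1 | intermediate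
13 | (3R,4S,4aR,8aR)-4-ethenyl-3-methyloctahydronaphthalen-2(1H)-one | C[C@H]1C(=O)C[C@H]2CCCC[C@H]2[C@@H]1C=C | intermediate
14 | lithium (1S,2R,4aS,8aR)-1-ethenyl-2-methyl-1,2,4a,5,6,7,8,8a-octahydronaphthalen-3-olate | C[C@H]1C([O-])=C[C@H]2CCCC[C@H]2[C@@H]1C=C.[Li+] | intermediate
15 | (1S,2R,4aS,8aR)-1-ethenyl-2-methyl-1,2,4a,5,6,7,8,8a-octahydronaphthalen-3-yl trifluoromethanesulfonate | C[C@H]1C(OS(=O)(=O)C(F)(F)F)=C[C@H]2CCCC[C@H]2[C@@H]1C=C | intermediate
16 | (1S,2R,4aS,8aR)-1-formyl-2-methyl-1,2,4a,5,6,7,8,8a-octahydronaphthalen-3-yl trifluoromethanesulfonate | C[C@H]1C(OS(=O)(=O)C(F)(F)F)=C[C@H]2CCCC[C@H]2[C@@H]1C=O | intermediate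
17 | (1R,2S,4aR,8aR)-2-methyl-1,2,4a,5,6,7,8,8a-octahydronaphthalene-1-carbaldehyde | C[C@H]1C=C[C@H]2CCCC[C@H]2[C@@H]1C=O | intermediate
18 | 2-chloro-4-nitropyridine 1-oxide | [O-][n+]1ccc(cc1Cl)[N+](=O)[O-] | starting material
19 | 2,4-bis[2-(trimethylsilyl)ethoxy]pyridine 1-oxide | C[Si](C)(C)CCOc1cc[n+]([O-])c(OCC[Si](C)(C)C)c1 | intermediate
20 | 5-iodo-2,4-bis[2-(trimethylsilyl)ethoxy]pyridine 1-oxide | C[Si](C)(C)CCOc1cc(OCC[Si](C)(C)C)[n+]([O-])cc1I | intermediate
21 | 4,4-dimethoxycyclohexa-2,5-dien-1-one | COC1(OC)C=CC(=O)C=C1 | starting material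
22 | {1-oxido-2,4-bis[2-(trimethylsilyl)ethoxy]pyridin-1-ium-5-yl}magnesium chloride | C[Si](C)(C)CCOc1cc(OCC[Si](C)(C)C)[n+]([O-])cc1[Mg]Cl | intermediate
23 | 5-(1-hydroxy-4,4-dimethoxycyclohexa-2,5-dien-1-yl)-2,4-bis[2-(trimethylsilyl)ethoxy]pyridine 1-oxide | COC1(OC)C=CC(O)(C=C1)c1c[n+]([O-])c(OCC[Si](C)(C)C)cc1OCC[Si](C)(C)C | intermediate
24 | 5-(1-hydroxy-4-oxocyclohexa-2,5-dien-1-yl)-2,4-bis[2-(trimethylsilyl)ethoxy]pyridine 1-oxide | O=C1C=CC(O)(C=C1)c1c[n+]([O-])c(OCC[Si](C)(C)C)cc1OCC[Si](C)(C)C | intermediate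
25 | 5-[4-oxo-1-(triethylsilyloxy)cyclohexa-2,5-dien-1-yl]-2,4-bis[2-(trimethylsilyl)ethoxy]pyridine 1-oxide | O=C1C=CC(O[Si](CC)(CC)CC)(C=C1)c1c[n+]([O-])c(OCC[Si](C)(C)C)cc1OCC[Si](C)(C)C | intermediate
26 | 5-[4-hydroxy-1-(triethylsilyloxy)cyclohexa-2,5-dien-1-yl]-2,4-bis[2-(trimethylsilyl)ethoxy]pyridine 1-oxide, 4-OH cis to the pyridyl ring (meso) | C[Si](C)(C)CCOc1cc(OCC[Si](C)(C)C)[n+]([O-])cc1[C@@]1(O[Si](CC)(CC)CC)C=C[C@@H](O)C=C1 | intermediate
27 | 5-[(1R,2S,5R,6R)-5-hydroxy-2-(triethylsilyloxy)-7-oxabicyclo[4.1.0]hept-3-en-2-yl]-2,4-bis[2-(trimethylsilyl)ethoxy]pyridine 1-oxide | C[Si](C)(C)CCOc1cc(OCC[Si](C)(C)C)[n+]([O-])cc1[C@@]1(O[Si](CC)(CC)CC)C=C[C@@H](O)[C@H]2O[C@H]21 | intermediate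
28 | 5-[(1R,2S,5R,6R)-5-hydroxy-2-(triethylsilyloxy)-7-oxabicyclo[4.1.0]heptan-2-yl]-2,4-bis[2-(trimethylsilyl)ethoxy]pyridine 1-oxide | C[Si](C)(C)CCOc1cc(OCC[Si](C)(C)C)[n+]([O-])cc1[C@@]1(O[Si](CC)(CC)CC)CC[C@@H](O)[C@H]2O[C@H]21 | intermediate
29 | 5-[(1R,2S,5R,6S)-2,5-bis(triethylsilyloxy)-7-oxabicyclo[4.1.0]heptan-2-yl]-2,4-bis[2-(trimethylsilyl)ethoxy]pyridine 1-oxide | C[Si](C)(C)CCOc1cc(OCC[Si](C)(C)C)[n+]([O-])cc1[C@@]1(O[Si](CC)(CC)CC)CC[C@@H](O[Si](CC)(CC)CC)[C@H]2O[C@H]21 | intermediate
30 | 5-[(1R,2S,5R,6S)-2,5-bis(triethylsilyloxy)-7-oxabicyclo[4.1.0]heptan-2-yl]-3-iodo-2,4-bis[2-(trimethylsilyl)ethoxy]pyridine 1-oxide | C[Si](C)(C)CCOc1c(I)c(OCC[Si](C)(C)C)[n+]([O-])cc1[C@@]1(O[Si](CC)(CC)CC)CC[C@@H](O[Si](CC)(CC)CC)[C@H]2O[C@H]21 | intermediate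
31 | {5-[(1R,2S,5R,6S)-2,5-bis(triethylsilyloxy)-7-oxabicyclo[4.1.0]heptan-2-yl]-1-oxido-2,4-bis[2-(trimethylsilyl)ethoxy]pyridin-1-ium-3-yl}magnesium chloride | C[Si](C)(C)CCOc1c([Mg]Cl)c(OCC[Si](C)(C)C)[n+]([O-])cc1[C@@]1(O[Si](CC)(CC)CC)CC[C@@H](O[Si](CC)(CC)CC)[C@H]2O[C@H]21 | intermediate
32 | 5-[(1R,2S,5R,6S)-2,5-bis(triethylsilyloxy)-7-oxabicyclo[4.1.0]heptan-2-yl]-3-{hydroxy[(1R,2S,4aR,8aR)-2-methyl-1,2,4a,5,6,7,8,8a-octahydronaphthalen-1-yl]methyl}-2,4-bis[2-(trimethylsilyl)ethoxy]pyridine 1-oxide (both carbinol epimers) | C[C@H]1C=C[C@H]2CCCC[C@H]2[C@@H]1C(O)c1c(OCC[Si](C)(C)C)[n+]([O-])cc(c1OCC[Si](C)(C)C)[C@@]1(O[Si](CC)(CC)CC)CC[C@@H](O[Si](CC)(CC)CC)[C@H]2O[C@H]21 | intermediate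
33 | 5-[(1R,2S,5R,6S)-2,5-bis(triethylsilyloxy)-7-oxabicyclo[4.1.0]heptan-2-yl]-3-[(1R,2S,4aR,8aR)-2-methyl-1,2,4a,5,6,7,8,8a-octahydronaphthalene-1-carbonyl]-2,4-bis[2-(trimethylsilyl)ethoxy]pyridine 1-oxide | C[C@H]1C=C[C@H]2CCCC[C@H]2[C@@H]1C(=O)c1c(OCC[Si](C)(C)C)[n+]([O-])cc(c1OCC[Si](C)(C)C)[C@@]1(O[Si](CC)(CC)CC)CC[C@@H](O[Si](CC)(CC)CC)[C@H]2O[C@H]21 | intermediate
34 | fischerin, 3-[(1R,2S,4aR,8aR)-2-methyl-1,2,4a,5,6,7,8,8a-octahydronaphthalene-1-carbonyl]-5-[(1R,2S,5R,6R)-2,5-dihydroxy-7-oxabicyclo[4.1.0]heptan-2-yl]-1,4-dihydroxypyridin-2(1H)-one | C[C@H]1C=C[C@H]2CCCC[C@H]2[C@@H]1C(=O)c1c(O)c([C@@]2(O)CC[C@@H](O)[C@H]3O[C@H]32)cn(O)c1=O | target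

## Step count and least certain steps

Total step count: 22. Longest linear sequence: 13 steps (steps 1–10, then 20–22). The heterocyclic branch (steps 11–19) has 9 steps before the union.

**Step 16 (key step).** The discrimination between the two enantiotopic alkenes may be poor, because the ring constraint and the coordinating N-oxide can disturb the catalyst. The bis-allylic alcohol may also be oxidised back to the dienone, or the dienol may aromatise by loss of silanol under the Lewis-acidic conditions. The fallback moves the asymmetric event to a different reaction. It sets out from 25, which is desymmetrised by copper-hydride-catalysed enantioselective conjugate reduction of one enone arm (Cu(OAc)2, chiral bisphosphine, silane) to 5-[(1R)-4-oxo-1-(triethylsilyloxy)cyclohex-2-en-1-yl]-2,4-bis[2-(trimethylsilyl)ethoxy]pyridine 1-oxide F1. Luche reduction gives the allylic alcohol with the hydroxyl cis to the pyridyl ring, F2. An achiral vanadyl acetylacetonate/tert-butyl hydroperoxide epoxidation directed by that hydroxyl then returns to the route at 28.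

**Step 15.** Hydride delivery to the dienone is controlled only by the remote C1' substituents and may show poor facial selectivity; any cis-configured dienol would lead to the wrong epoxide face. The fallback reduces before silylation. It sets out from 24, where the small free hydroxyl and the large aryl group reinforce each other, and gives the diol with the two hydroxyls trans, 5-(1,4-dihydroxycyclohexa-2,5-dien-1-yl)-2,4-bis[2-(trimethylsilyl)ethoxy]pyridine 1-oxide F3. Both hydroxyls are silylated to the bis(triethylsilyl) ether F4. The secondary allylic silyl ether alone is then removed with pyridine-buffered HF·pyridine, returning at 26.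

**Step 13.** The iodine–magnesium exchange on the N-oxide may be incomplete, the Grignard reagent may add to the N-oxide ring at C6, or the tertiary bis-allylic carbinol may ionise during ketal hydrolysis. The fallback builds the quinol by dearomatisation instead. It sets out from 20, which is joined by Suzuki–Miyaura coupling with 4-hydroxyphenylboronic acid to 5-(4-hydroxyphenyl)-2,4-bis[2-(trimethylsilyl)ethoxy]pyridine 1-oxide F5. Oxidation with (diacetoxyiodo)benzene in aqueous acetonitrile then gives the para-quinol, returning at 24.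

**Step 20.** Addition of a doubly ortho-substituted aryl-magnesium to an α-branched aldehyde may be slow, so that enolisation of the aldehyde or attack on the epoxide competes. The fallback uses a chromium-mediated coupling instead of a magnesium reagent: 30 and 17 are joined directly under Nozaki–Hiyama–Kishi conditions (CrCl2, catalytic NiCl2, DMF) to give 32. This makes no new compound (F0).

**Step 22.** Removing four groups in one pot may cause base-induced epoxide migration at the freed tertiary alkoxide, ionisation of the tertiary carbinol if the medium becomes acidic, or incomplete cleavage of the hindered 4-silylethyl ether. The fallback separates the two cleavage mechanisms. It sets out from 33. Pyridine-buffered HF·pyridine removes only the two triethylsilyl ethers and gives 5-[(1R,2S,5R,6R)-2,5-dihydroxy-7-oxabicyclo[4.1.0]heptan-2-yl]-3-[(1R,2S,4aR,8aR)-2-methyl-1,2,4a,5,6,7,8,8a-octahydronaphthalene-1-carbonyl]-2,4-bis[2-(trimethylsilyl)ethoxy]pyridine 1-oxide F6. Anhydrous tris(dimethylamino)sulfonium difluorotrimethylsilicate in DMF at 0 °C then removes the two silylethyl groups and reaches 34.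

## Further compounds

F1 | step 16 | 5-[(1R)-4-oxo-1-(triethylsilyloxy)cyclohex-2-en-1-yl]-2,4-bis[2-(trimethylsilyl)ethoxy]pyridine 1-oxide | C[Si](C)(C)CCOc1cc(OCC[Si](C)(C)C)[n+]([O-])cc1[C@@]1(O[Si](CC)(CC)CC)CCC(=O)C=C1
F2 | step 16 | 5-[4-hydroxy-1-(triethylsilyloxy)cyclohex-2-en-1-yl]-2,4-bis[2-(trimethylsilyl)ethoxy]pyridine 1-oxide, 4-OH cis to the pyridyl ring | C[Si](C)(C)CCOc1cc(OCC[Si](C)(C)C)[n+]([O-])cc1[C@@]1(O[Si](CC)(CC)CC)CC[C@@H](O)C=C1
F3 | step 15 | 5-(1,4-dihydroxycyclohexa-2,5-dien-1-yl)-2,4-bis[2-(trimethylsilyl)ethoxy]pyridine 1-oxide, hydroxyls trans (meso) | C[Si](C)(C)CCOc1cc(OCC[Si](C)(C)C)[n+]([O-])cc1[C@@]1(O)C=C[C@@H](O)C=C1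
F4 | step 15 | 5-[1,4-bis(triethylsilyloxy)cyclohexa-2,5-dien-1-yl]-2,4-bis[2-(trimethylsilyl)ethoxy]pyridine 1-oxide, silyloxy groups trans (meso) | C[Si](C)(C)CCOc1cc(OCC[Si](C)(C)C)[n+]([O-])cc1[C@@]1(O[Si](CC)(CC)CC)C=C[C@@H](O[Si](CC)(CC)CC)C=C1
F5 | step 13 | 5-(4-hydroxyphenyl)-2,4-bis[2-(trimethylsilyl)ethoxy]pyridine 1-oxide | C[Si](C)(C)CCOc1cc(OCC[Si](C)(C)C)[n+]([O-])cc1-c1ccc(O)cc1
F0 | step 20 | none | none
F6 | step 22 | 5-[(1R,2S,5R,6R)-2,5-dihydroxy-7-oxabicyclo[4.1.0]heptan-2-yl]-3-[(1R,2S,4aR,8aR)-2-methyl-1,2,4a,5,6,7,8,8a-octahydronaphthalene-1-carbonyl]-2,4-bis[2-(trimethylsilyl)ethoxy]pyridine 1-oxide | C[C@H]1C=C[C@H]2CCCC[C@H]2[C@@H]1C(=O)c1c(OCC[Si](C)(C)C)[n+]([O-])cc(c1OCC[Si](C)(C)C)[C@@]1(O)CC[C@@H](O)[C@H]2O[C@H]21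
A1 | alternative 1 | 4-(tert-butyldimethylsilyloxy)-2,3-epoxycyclohexan-1-one, epoxide cis to the silyloxy group, configured as C4'–C6' of the target | O=C1CC[C@@H](O[Si](C)(C)C(C)(C)C)[C@H]2O[C@H]21
A2 | alternative 1 | (2E,8E,10E)-dodeca-2,8,10-trienal | C/C=C/C=C/CCCC/C=C/C=O
A3 | alternative 1 | ketone adduct with the tertiary hydroxyl cis to the epoxide (C1' epimer of the required carbinol) | C[Si](C)(C)CCOc1cc(OCC[Si](C)(C)C)[n+]([O-])cc1[C@]1(O)CC[C@@H](O[Si](C)(C)C(C)(C)C)[C@H]2O[C@H]21
A4 | alternative 2 | (5S)-5-(4-hydroxybenzyl)-3-[(1R,2S,4aR,8aR)-2-methyl-1,2,4a,5,6,7,8,8a-octahydronaphthalene-1-carbonyl]tetramic acid | C[C@H]1C=C[C@H]2CCCC[C@H]2[C@@H]1C(=O)C1=C(O)[C@H](Cc2ccc(O)cc2)NC1=O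
A5 | alternative 2 | 4-hydroxy-5-(4-hydroxyphenyl)-3-[(1R,2S,4aR,8aR)-2-methyl-1,2,4a,5,6,7,8,8a-octahydronaphthalene-1-carbonyl]pyridin-2(1H)-one | C[C@H]1C=C[C@H]2CCCC[C@H]2[C@@H]1C(=O)c1c(O)c(-c2ccc(O)cc2)c[nH]c1=O
A6 | alternative 3 | 5-(cyclohexa-1,3-dien-1-yl)-2,4-bis[2-(trimethylsilyl)ethoxy]pyridine 1-oxide | C[Si](C)(C)CCOc1cc(OCC[Si](C)(C)C)[n+]([O-])cc1C1=CC=CCC1
A7 | alternative 3 | 5-(2,3-dioxabicyclo[2.2.2]oct-5-en-1-yl)-2,4-bis[2-(trimethylsilyl)ethoxy]pyridine 1-oxide (racemic) | C[Si](C)(C)CCOc1cc(OCC[Si](C)(C)C)[n+]([O-])cc1C12CCC(C=C1)OO2
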